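## Retrosynthetic overview

1. Target 31 ⇐ 30: the (Z)-enol acetate is made last, by Ru-catalysed anti-Markovnikov addition of AcOH to a C10 ethynyl group. 30 ⇐ 24 by O8 angeloylation, desilylation with 6,12-lactonisation, and O9 acetylation.
2. Key disconnection C7–C8: the cyclohexane (C5–C10) of 24 is closed by a SmI2 ketyl–olefin cyclisation of the open-chain C8 aldehyde 23 onto C7 of its 2-(phenylsulfonylmethyl)enoate; loss of sulfinate unveils C11=C13. Enabling feature: the γ-hydroxy-α-methylene-ester array O8–C8–C7–C11(=C13)–C12, sitting on a six-membered ring whose other substituents (C5, C6, C9, C10) can all be equatorial.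
3. 23 ⇐ acid 9: C1 acid → ethynyl (Ohira–Bestmann); 6,7-acetonide → C7 aldehyde → thia-Michael/HWE acceptor; 8-OPMB → C8 aldehyde.
4. C10–C5 bond (quaternary C10, C5 and the isopropenyl group) by a chelated dianion Ireland–Claisen rearrangement of ester 8; C9 comes from a thiazolidinethione aldol, C6 from (S)-glyceraldehyde acetonide.
5. Ring order: carbocycle first (step 16), then the trans-fused γ-lactone (step 18).

Key step: step 16

Remark: elemane locants are used for all intermediates (ring C5–C10; C14 = CH3 on C10; C1/C2 = two-carbon branch on C10; C3/C4/C15 = isopropenyl on C5; C11–C13 = methylene-lactone unit), the SMILES are authoritative for configuration, and compounds 19–23 are drawn as the expected major (Z) isomer of an E/Z mixture that is carried on as such.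
Remark: 1 and 5 are taken as purchased (1 freshly distilled); if 5 is not stocked it is one N-acylation from commercial (R)-4-benzylthiazolidine-2-thione.

## Route

Step 1
Reactants: 1 (S)-2,2-dimethyl-1,3-dioxolane-4-carbaldehyde; 2 ethyl 2-(triphenylphosphoranylidene)propanoate
Product: 3 ethyl (2E)-3-[(4R)-2,2-dimethyl-1,3-dioxolan-4-yl]-2-methylprop-2-enoate
Conditions: CH2Cl2, 0 °C → rt
Reagents that add atoms: none
Why: Wittig olefination with a stabilised α-branched ylide should be E-selective and leaves the dioxolane stereocentre (future C6, chiral pool) untouched.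

Step 2
Reactants: 3 ethyl (2E)-3-[(4R)-2,2-dimethyl-1,3-dioxolan-4-yl]-2-methylprop-2-enoate
Product: 4 (2E)-3-[(4R)-2,2-dimethyl-1,3-dioxolan-4-yl]-2-methylprop-2-en-1-ol
Conditions: DIBAL-H (2.2 equiv), CH2Cl2, −78 °C; Rochelle salt
Reagents that add atoms: none
Why: DIBAL-H 1,2-reduction of an enoate to the allylic alcohol; no stereocentre is involved.

Step 3
Reactants: 5 (R)-4-benzyl-3-propanoyl-1,3-thiazolidine-2-thione; 6 2-[(4-methoxybenzyl)oxy]acetaldehyde
Product: 7 Evans-syn aldol adduct (2R,3R)-1-[(4R)-4-benzyl-2-thioxo-1,3-thiazolidin-3-yl]-3-hydroxy-4-[(4-methoxybenzyl)oxy]-2-methylbutan-1-one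
Conditions: TiCl4 (1.05 equiv), i-Pr2NEt (1.1 equiv), NMP (1.1 equiv), CH2Cl2, 0 °C; then 6, −78 → 0 °C
Reagents that add atoms: none
Why: Crimmins titanium-enolate aldol (Evans-syn mode) in which the auxiliary sets C9 as R; the C10 centre formed here is erased in step 5.

Step 4
Reactants: 7 Evans-syn aldol adduct; 4 (2E)-3-[(4R)-2,2-dimethyl-1,3-dioxolan-4-yl]-2-methylprop-2-en-1-ol
Product: 8 (2E)-3-[(4R)-2,2-dimethyl-1,3-dioxolan-4-yl]-2-methylprop-2-en-1-yl (2R,3R)-3-hydroxy-4-[(4-methoxybenzyl)oxy]-2-methylbutanoate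
Conditions: 4 (1.1 equiv), DMAP (0.3 equiv), CH2Cl2, rt
Reagents that add atoms: none
Why: N-acylthiazolidinethiones are active amides that primary alcohols displace under DMAP catalysis (auxiliary removal by alcoholysis), so the allyl ester forms without touching C9.

Step 5
Reactants: 8 β-hydroxy allyl ester
Product: 9 (2S,3R)-2-{(1S)-1-[(4R)-2,2-dimethyl-1,3-dioxolan-4-yl]-2-methylprop-2-en-1-yl}-3-hydroxy-4-[(4-methoxybenzyl)oxy]-2-methylbutanoic acid
Conditions: LDA (3.2 equiv), THF, −78 °C → rt (→ 45 °C if needed); 1 M HCl work-up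
Reagents that add atoms: none
Why: Ireland–Claisen-type [3,3] rearrangement of a β-hydroxy ester dianion, in which the lithium chelate fixes the enolate geometry (C9 cis to OLi) and directs the new C10–C5 bond anti to O9 as in Fráter–Seebach alkylation, while the chair transition state with the (E)-allyl unit reacting anti to the C6–O bond (C6–H eclipsing the alkene, A(1,3) control) should set the quaternary C10 and C5 and deliver the isopropenyl group.

Step 6
Reactants: 9 Claisen acid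
Product: 10 (2R,3R)-2-{(1S)-1-[(4R)-2,2-dimethyl-1,3-dioxolan-4-yl]-2-methylprop-2-en-1-yl}-4-[(4-methoxybenzyl)oxy]-2-methylbutane-1,3-diol
Conditions: LiAlH4 (3 equiv), THF, 0 °C → reflux; Fieser work-up
Reagents that add atoms: none
Why: LiAlH4 reduction of the α-quaternary carboxylic acid to the neopentyl primary alcohol; no stereocentre is involved.

Step 7
Reactants: 10 1,3-diol
Product: 11 bis-TES ether (C1-OTES and 9-OTES) of 10
Conditions: TESCl (3 equiv), imidazole, DMAP (cat.), DMF, rt → 40 °C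
Reagents that add atoms: chlorotriethylsilane, CC[Si](Cl)(CC)CC
Why: Standard silyl ether formation on both hydroxyls, chosen so that the acetonide is not exposed to a silyl triflate.

Step 8
Reactants: 11 bis-TES ether
Product: 12 (2S,3R)-2-{(1S)-1-[(4R)-2,2-dimethyl-1,3-dioxolan-4-yl]-2-methylprop-2-en-1-yl}-4-[(4-methoxybenzyl)oxy]-2-methyl-3-[(triethylsilyl)oxy]butanal
Conditions: (COCl)2, DMSO, CH2Cl2, −78 → −30 °C; Et3N, → rt
Reagents that add atoms: none
Why: Swern conditions cleave and oxidise a primary TES ether in the presence of a secondary one (one-pot deprotection–oxidation), giving the non-enolisable C1 aldehyde with O9 still protected.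

Step 9
Reactants: 12 C1 aldehyde
Product: 13 (4R)-4-{(1S,2R,3R)-2-ethynyl-4-[(4-methoxybenzyl)oxy]-2-methyl-1-(prop-1-en-2-yl)-3-[(triethylsilyl)oxy]butyl}-2,2-dimethyl-1,3-dioxolane
Conditions: dimethyl (1-diazo-2-oxopropyl)phosphonate, K2CO3, MeOH, 0 °C → rt
Reagents that add atoms: dimethyl (1-diazo-2-oxopropyl)phosphonate, CC(=O)C(=[N+]=[N-])P(=O)(OC)OC
Why: Ohira–Bestmann (Seyferth–Gilbert) homologation turns the aldehyde into the terminal alkyne (C1≡C2); the α-quaternary centre cannot epimerise and the silylated O9 blocks retro-aldol cleavage.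

Step 10
Reactants: 13 alkyne acetonide
Product: 14 (2R,3S,4R,5R)-4-ethynyl-6-[(4-methoxybenzyl)oxy]-4-methyl-3-(prop-1-en-2-yl)hexane-1,2,5-triol
Conditions: AcOH/H2O/THF (3:1:1), 45 °C
Reagents that add atoms: none
Why: Mild acid hydrolysis of the terminal acetonide; the secondary TES ether is deliberately lost as well, while the PMB ether, alkyne and isopropenyl group should survive.

Step 11
Reactants: 14 triol
Product: 15 tris-TES ether (6-, 7- and 9-OTES) of 14
Conditions: TESOTf (4 equiv), 2,6-lutidine, CH2Cl2, −78 → 0 °C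
Reagents that add atoms: triethylsilyl trifluoromethanesulfonate, CC[Si](CC)(CC)OS(=O)(=O)C(F)(F)F
Why: Exhaustive silylation with a silyl triflate, which also reaches the hindered neopentyl O9.

Step 12
Reactants: 15 tris-TES ether
Product: 16 (2R,3S,4R,5R)-4-ethynyl-6-[(4-methoxybenzyl)oxy]-4-methyl-3-(prop-1-en-2-yl)-2,5-bis[(triethylsilyl)oxy]hexanal
Conditions: (COCl)2, DMSO, CH2Cl2, −78 → −30 °C; Et3N, → rt
Reagents that add atoms: none
Why: The same selective Swern deprotection–oxidation of the only primary TES ether gives the C7 aldehyde with O6 and O9 still silylated.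

Step 13
Reactants: 16 C7 aldehyde; 17 ethyl 2-(diethoxyphosphoryl)prop-2-enoate
Product: 19 ethyl (2Z,4S,5S,6R,7R)-6-ethynyl-8-[(4-methoxybenzyl)oxy]-6-methyl-2-[(phenylsulfanyl)methyl]-5-(prop-1-en-2-yl)-4,7-bis[(triethylsilyl)oxy]oct-2-enoate, via phosphonate thia-Michael adduct 18 (not isolated)
Conditions: PhSNa (1.1 equiv), 17 (1.1 equiv), THF, 0 °C; then 16, −78 °C → rt
Reagents that add atoms: sodium benzenethiolate, [Na+].[S-]c1ccccc1
Why: Tandem thia-Michael/Horner–Wadsworth–Emmons reaction, in which thiolate addition to the vinylphosphonate generates the phosphonate anion that olefinates the aldehyde; alkene geometry is irrelevant because step 16 is convergent.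

Step 14
Reactants: 19 sulfide enoate
Product: 20 ethyl (2Z,4S,5S,6R,7R)-6-ethynyl-8-hydroxy-6-methyl-2-[(phenylsulfanyl)methyl]-5-(prop-1-en-2-yl)-4,7-bis[(triethylsilyl)oxy]oct-2-enoate
Conditions: DDQ (1.3 equiv), CH2Cl2/pH 7 buffer, 0 °C
Reagents that add atoms: none
Why: Oxidative PMB cleavage with DDQ, which aryl sulfides, silyl ethers, the alkyne and the alkenes should tolerate (as in thioglycoside chemistry).

Step 15
Reactants: 20 C8 alcohol
Product: 23 ethyl (2Z,4S,5S,6R,7R)-2-[(benzenesulfonyl)methyl]-6-ethynyl-6-methyl-8-oxo-5-(prop-1-en-2-yl)-4,7-bis[(triethylsilyl)oxy]oct-2-enoate, via aldehyde sulfide 21 (not isolated), via aldehyde sulfoxide 22 (not isolated)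
Conditions: TPAP (10 mol%), NMO (5 equiv), 4 Å MS, MeCN, rt → 40 °C
Reagents that add atoms: N-methylmorpholine N-oxide, C[N+]1([O-])CCOCC1
Why: One TPAP/NMO operation performs the Ley–Griffith oxidation of the primary alcohol to the C8 aldehyde and the known TPAP oxidation of the sulfide to the sulfone, leaving the isolated alkenes and the alkyne alone.

Step 16
Reactants: 23 aldehyde–allyl sulfone (E/Z mixture)
Product: 24 ethyl 2-[(1R,2R,3R,4R,5S,6R)-4-ethynyl-2-hydroxy-4-methyl-5-(prop-1-en-2-yl)-3,6-bis[(triethylsilyl)oxy]cyclohexyl]prop-2-enoate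
Conditions: SmI2 (2.3 equiv, 0.1 M in THF), THF, −78 °C, slow addition of 23 at high dilution; sat. aq. NH4Cl at −78 °C
Reagents that add atoms: none
Why: Single-electron reduction of the C8 aldehyde gives a samarium ketyl that adds 6-exo-trig to C7 of the 2-(sulfonylmethyl)enoate, and the resulting C11 α-ester radical is reduced to the Sm(III) enolate (or fragments directly) and expels benzenesulfinate to reveal the C11=C13 methylene, so the carbocycle and the exocyclic alkene are made together. The closest known reaction types are SmI2 aldehyde–enoate ketyl–olefin cyclisations and SmI2 ketyl additions to allylic sulfones or sulfides that end in β-elimination. The only ring closed is the cyclohexane (C5–C10), by 6-exo-trig radical closure through a chair in which 9-OTES, the C5 isopropenyl group, 6-OTES and the C10 ethynyl group are equatorial and the C14 methyl is axial. C7 is set by this chair together with A(1,3) strain (C6–H eclipses the C7=C11 bond whichever C11 substituent is cis), so C8 attacks the alkene face anti to 6-OTES and the acrylate ends equatorial and trans to O6; C8 is set by the bulky O–Sm(III) ketyl oxygen taking the pseudo-equatorial position anti to the enoate, which should give the 7,8-trans and 8,9-trans alcohol. The step needs chemoselectivity for the electron-poor alkene over the isopropenyl and ethynyl groups, which the nucleophilic ketyl secures, and it is stereoconvergent for the E/Z mixture of 23 because C11 returns to sp2 and the alkene geometry is erased; both possible entry points (ketyl first, or allylsamarium after sulfone loss) form the same C7–C8 bond.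

Step 17
Reactants: 24 hydroxy acrylate; 25 angelic acid [(2Z)-2-methylbut-2-enoic acid]
Product: 27 ethyl 2-[(1R,2R,3R,4R,5S,6R)-4-ethynyl-4-methyl-2-{[(2Z)-2-methylbut-2-enoyl]oxy}-5-(prop-1-en-2-yl)-3,6-bis[(triethylsilyl)oxy]cyclohexyl]prop-2-enoate, via angelic 2,4,6-trichlorobenzoic anhydride 26 (not isolated)
Conditions: 25, 2,4,6-Cl3C6H2COCl, Et3N, PhMe, rt; then 24, DMAP, PhMe, 80 °C
Reagents that add atoms: none
Why: Yamaguchi esterification through the mixed anhydride is the established way to acylate hindered secondary alcohols with angelic acid while keeping Z→E isomerisation to the tiglate low; C8 is not affected.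

Step 18
Reactants: 27 angelate bis-TES ether
Product: 29 (3aS,4R,5R,6R,7S,7aR)-6-ethynyl-5-hydroxy-6-methyl-3-methylidene-2-oxo-7-(prop-1-en-2-yl)octahydro-1-benzofuran-4-yl (2Z)-2-methylbut-2-enoate, via diol ethyl ester 28 (not isolated)
Conditions: HF·pyridine, pyridine, THF, 0 °C → rt; then CSA (cat.), PhMe, 50 °C
Reagents that add atoms: none
Why: Fluoride desilylation followed by acid-catalysed lactonisation, in which only the free O6 is γ to the ester carbonyl (O8 is acylated and the equatorial O9 cannot reach C12), so the trans-fused α-methylene-γ-lactone should form with retention at C6.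

Step 19
Reactants: 29 hydroxy lactone
Product: 30 (3aS,4R,5R,6R,7S,7aR)-5-(acetyloxy)-6-ethynyl-6-methyl-3-methylidene-2-oxo-7-(prop-1-en-2-yl)octahydro-1-benzofuran-4-yl (2Z)-2-methylbut-2-enoate
Conditions: Ac2O, DMAP (cat.), pyridine, CH2Cl2, 0 °C → rt
Reagents that add atoms: acetic anhydride, CC(=O)OC(C)=O
Why: DMAP-catalysed acetylation of the remaining (neopentyl, equatorial) C9 hydroxyl with retention.

Step 20
Reactants: 30 ethynyl lactone
Product: 31 target, (3aS,4R,5R,6S,7S,7aR)-5-(acetyloxy)-6-[(Z)-2-(acetyloxy)ethenyl]-6-methyl-3-methylidene-2-oxo-7-(prop-1-en-2-yl)octahydro-1-benzofuran-4-yl (2Z)-2-methylbut-2-enoate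
Conditions: Ru(η3-2-methylallyl)2(dppb) (5 mol%), AcOH (2 equiv), PhMe, 65 °C
Reagents that add atoms: acetic acid, CC(=O)O
Why: Ru-catalysed anti-Markovnikov hydro-acyloxylation of a terminal alkyne (via a Ru-vinylidene) places the acetate on the terminal carbon and should give the (Z)-enol ester; the phosphine-free-in-solution catalyst avoids conjugate addition to the methylene lactone.

## Compound list

1 | (S)-2,2-dimethyl-1,3-dioxolane-4-carbaldehyde | O=C[C@@H]1COC(C)(C)O1 | starting material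
2 | ethyl 2-(triphenylphosphoranylidene)propanoate | CCOC(=O)C(C)=P(c1ccccc1)(c1ccccc1)c1ccccc1 | starting material
3 | ethyl (2E)-3-[(4R)-2,2-dimethyl-1,3-dioxolan-4-yl]-2-methylprop-2-enoate | CCOC(=O)/C(C)=C/[C@@H]1COC(C)(C)O1 | intermediate
4 | (2E)-3-[(4R)-2,2-dimethyl-1,3-dioxolan-4-yl]-2-methylprop-2-en-1-ol | OC/C(C)=C/[C@@H]1COC(C)(C)O1 | intermediate
5 | (R)-4-benzyl-3-propanoyl-1,3-thiazolidine-2-thione | CCC(=O)N1[C@H](Cc2ccccc2)CSC1=S | starting material
6 | 2-[(4-methoxybenzyl)oxy]acetaldehyde | COc1ccc(COCC=O)cc1 | starting material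
7 | (2R,3R)-1-[(4R)-4-benzyl-2-thioxo-1,3-thiazolidin-3-yl]-3-hydroxy-4-[(4-methoxybenzyl)oxy]-2-methylbutan-1-one | COc1ccc(COC[C@H](O)[C@@H](C)C(=O)N2[C@H](Cc3ccccc3)CSC2=S)cc1 | intermediate
8 | (2E)-3-[(4R)-2,2-dimethyl-1,3-dioxolan-4-yl]-2-methylprop-2-en-1-yl (2R,3R)-3-hydroxy-4-[(4-methoxybenzyl)oxy]-2-methylbutanoate | COc1ccc(COC[C@H](O)[C@@H](C)C(=O)OC/C(C)=C/[C@@H]2COC(C)(C)O2)cc1 | intermediate
9 | (2S,3R)-2-{(1S)-1-[(4R)-2,2-dimethyl-1,3-dioxolan-4-yl]-2-methylprop-2-en-1-yl}-3-hydroxy-4-[(4-methoxybenzyl)oxy]-2-methylbutanoic acid | COc1ccc(COC[C@H](O)[C@@](C)(C(=O)O)[C@H](C(C)=C)[C@@H]2COC(C)(C)O2)cc1 | intermediate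
10 | (2R,3R)-2-{(1S)-1-[(4R)-2,2-dimethyl-1,3-dioxolan-4-yl]-2-methylprop-2-en-1-yl}-4-[(4-methoxybenzyl)oxy]-2-methylbutane-1,3-diol | COc1ccc(COC[C@H](O)[C@@](C)(CO)[C@H](C(C)=C)[C@@H]2COC(C)(C)O2)cc1 | intermediate
11 | (4R)-4-{(1S,2R,3R)-4-[(4-methoxybenzyl)oxy]-2-methyl-1-(prop-1-en-2-yl)-3-[(triethylsilyl)oxy]-2-{[(triethylsilyl)oxy]methyl}butyl}-2,2-dimethyl-1,3-dioxolane | COc1ccc(COC[C@H](O[Si](CC)(CC)CC)[C@@](C)(CO[Si](CC)(CC)CC)[C@H](C(C)=C)[C@@H]2COC(C)(C)O2)cc1 | intermediate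
12 | (2S,3R)-2-{(1S)-1-[(4R)-2,2-dimethyl-1,3-dioxolan-4-yl]-2-methylprop-2-en-1-yl}-4-[(4-methoxybenzyl)oxy]-2-methyl-3-[(triethylsilyl)oxy]butanal | COc1ccc(COC[C@H](O[Si](CC)(CC)CC)[C@@](C)(C=O)[C@H](C(C)=C)[C@@H]2COC(C)(C)O2)cc1 | intermediate
13 | (4R)-4-{(1S,2R,3R)-2-ethynyl-4-[(4-methoxybenzyl)oxy]-2-methyl-1-(prop-1-en-2-yl)-3-[(triethylsilyl)oxy]butyl}-2,2-dimethyl-1,3-dioxolane | COc1ccc(COC[C@H](O[Si](CC)(CC)CC)[C@@](C)(C#C)[C@H](C(C)=C)[C@@H]2COC(C)(C)O2)cc1 | intermediate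
14 | (2R,3S,4R,5R)-4-ethynyl-6-[(4-methoxybenzyl)oxy]-4-methyl-3-(prop-1-en-2-yl)hexane-1,2,5-triol | COc1ccc(COC[C@H](O)[C@@](C)(C#C)[C@H](C(C)=C)[C@@H](O)CO)cc1 | intermediate
15 | tris(triethylsilyl) ether of 14 (6-, 7- and 9-OTES; 5S,6R,9R,10R) | COc1ccc(COC[C@H](O[Si](CC)(CC)CC)[C@@](C)(C#C)[C@H](C(C)=C)[C@@H](O[Si](CC)(CC)CC)CO[Si](CC)(CC)CC)cc1 | intermediate
16 | (2R,3S,4R,5R)-4-ethynyl-6-[(4-methoxybenzyl)oxy]-4-methyl-3-(prop-1-en-2-yl)-2,5-bis[(triethylsilyl)oxy]hexanal | COc1ccc(COC[C@H](O[Si](CC)(CC)CC)[C@@](C)(C#C)[C@H](C(C)=C)[C@@H](O[Si](CC)(CC)CC)C=O)cc1 | intermediate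
17 | ethyl 2-(diethoxyphosphoryl)prop-2-enoate | C=C(C(=O)OCC)P(=O)(OCC)OCC | starting material
18 | ethyl 2-(diethoxyphosphoryl)-3-(phenylsulfanyl)propanoate (present as its sodium salt) | CCOC(=O)C(CSc1ccccc1)P(=O)(OCC)OCC | intermediate (not isolated)
19 | ethyl (2Z,4S,5S,6R,7R)-6-ethynyl-8-[(4-methoxybenzyl)oxy]-6-methyl-2-[(phenylsulfanyl)methyl]-5-(prop-1-en-2-yl)-4,7-bis[(triethylsilyl)oxy]oct-2-enoate (Z drawn; E isomer carried along) | COc1ccc(COC[C@H](O[Si](CC)(CC)CC)[C@@](C)(C#C)[C@H](C(C)=C)[C@@H](O[Si](CC)(CC)CC)/C=C(\CSc2ccccc2)C(=O)OCC)cc1 | intermediate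
20 | ethyl (2Z,4S,5S,6R,7R)-6-ethynyl-8-hydroxy-6-methyl-2-[(phenylsulfanyl)methyl]-5-(prop-1-en-2-yl)-4,7-bis[(triethylsilyl)oxy]oct-2-enoate | OC[C@H](O[Si](CC)(CC)CC)[C@@](C)(C#C)[C@H](C(C)=C)[C@@H](O[Si](CC)(CC)CC)/C=C(\CSc1ccccc1)C(=O)OCC | intermediate
21 | ethyl (2Z,4S,5S,6R,7R)-6-ethynyl-6-methyl-8-oxo-2-[(phenylsulfanyl)methyl]-5-(prop-1-en-2-yl)-4,7-bis[(triethylsilyl)oxy]oct-2-enoate | O=C[C@H](O[Si](CC)(CC)CC)[C@@](C)(C#C)[C@H](C(C)=C)[C@@H](O[Si](CC)(CC)CC)/C=C(\CSc1ccccc1)C(=O)OCC | intermediate (not isolated)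
22 | ethyl (2Z,4S,5S,6R,7R)-2-[(benzenesulfinyl)methyl]-6-ethynyl-6-methyl-8-oxo-5-(prop-1-en-2-yl)-4,7-bis[(triethylsilyl)oxy]oct-2-enoate (both sulfur epimers) | O=C[C@H](O[Si](CC)(CC)CC)[C@@](C)(C#C)[C@H](C(C)=C)[C@@H](O[Si](CC)(CC)CC)/C=C(\CS(=O)c1ccccc1)C(=O)OCC | intermediate (not isolated)
23 | ethyl (2Z,4S,5S,6R,7R)-2-[(benzenesulfonyl)methyl]-6-ethynyl-6-methyl-8-oxo-5-(prop-1-en-2-yl)-4,7-bis[(triethylsilyl)oxy]oct-2-enoate (Z drawn; E isomer carried along) | O=C[C@H](O[Si](CC)(CC)CC)[C@@](C)(C#C)[C@H](C(C)=C)[C@@H](O[Si](CC)(CC)CC)/C=C(\CS(=O)(=O)c1ccccc1)C(=O)OCC | intermediate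
24 | ethyl 2-[(1R,2R,3R,4R,5S,6R)-4-ethynyl-2-hydroxy-4-methyl-5-(prop-1-en-2-yl)-3,6-bis[(triethylsilyl)oxy]cyclohexyl]prop-2-enoate | C=C(C(=O)OCC)[C@@H]1[C@@H](O)[C@H](O[Si](CC)(CC)CC)[C@@](C)(C#C)[C@H](C(C)=C)[C@H]1O[Si](CC)(CC)CC | intermediate
25 | angelic acid, (2Z)-2-methylbut-2-enoic acid | C/C=C(/C)C(=O)O | starting material
26 | (2Z)-2-methylbut-2-enoic 2,4,6-trichlorobenzoic anhydride | C/C=C(/C)C(=O)OC(=O)c1c(Cl)cc(Cl)cc1Cl | intermediate (not isolated)
27 | ethyl 2-[(1R,2R,3R,4R,5S,6R)-4-ethynyl-4-methyl-2-{[(2Z)-2-methylbut-2-enoyl]oxy}-5-(prop-1-en-2-yl)-3,6-bis[(triethylsilyl)oxy]cyclohexyl]prop-2-enoate | C=C(C(=O)OCC)[C@@H]1[C@@H](OC(=O)/C(C)=C\C)[C@H](O[Si](CC)(CC)CC)[C@@](C)(C#C)[C@H](C(C)=C)[C@H]1O[Si](CC)(CC)CC | intermediate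
28 | ethyl 2-[(1S,2R,3R,4R,5S,6R)-4-ethynyl-3,6-dihydroxy-4-methyl-2-{[(2Z)-2-methylbut-2-enoyl]oxy}-5-(prop-1-en-2-yl)cyclohexyl]prop-2-enoate | C=C(C(=O)OCC)[C@@H]1[C@@H](OC(=O)/C(C)=C\C)[C@H](O)[C@@](C)(C#C)[C@H](C(C)=C)[C@H]1O | intermediate (not isolated)
29 | (3aS,4R,5R,6R,7S,7aR)-6-ethynyl-5-hydroxy-6-methyl-3-methylidene-2-oxo-7-(prop-1-en-2-yl)octahydro-1-benzofuran-4-yl (2Z)-2-methylbut-2-enoate | C=C1C(=O)O[C@H]2[C@H]1[C@@H](OC(=O)/C(C)=C\C)[C@H](O)[C@@](C)(C#C)[C@@H]2C(=C)C | intermediate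
30 | (3aS,4R,5R,6R,7S,7aR)-5-(acetyloxy)-6-ethynyl-6-methyl-3-methylidene-2-oxo-7-(prop-1-en-2-yl)octahydro-1-benzofuran-4-yl (2Z)-2-methylbut-2-enoate | C=C1C(=O)O[C@H]2[C@H]1[C@@H](OC(=O)/C(C)=C\C)[C@H](OC(C)=O)[C@@](C)(C#C)[C@@H]2C(=C)C | intermediate
31 | (3aS,4R,5R,6S,7S,7aR)-5-(acetyloxy)-6-[(Z)-2-(acetyloxy)ethenyl]-6-methyl-3-methylidene-2-oxo-7-(prop-1-en-2-yl)octahydro-1-benzofuran-4-yl (2Z)-2-methylbut-2-enoate (CNP0582479.1) | C=C1C(=O)O[C@H]2[C@H]1[C@@H](OC(=O)/C(C)=C\C)[C@H](OC(C)=O)[C@@](C)(/C=C\OC(C)=O)[C@@H]2C(=C)C | target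

## Summary and risks

Total step count: 20.
Longest linear sequence: 19 steps (1 → 2 → 4 → 5 → … → 20); the aldol branch (step 3) joins at step 4.

Three steps most likely to fail:

Step 5 (dianion Ireland–Claisen). What may go wrong: retro-aldol fragmentation of the β-alkoxide ester enolate on warming, and erosion of facial control while the congested quaternary C10–C5 bond forms (the chelate-directed enolate face and the C6-directed allyl face must cooperate). Fallback, setting out from 8 and coming back at 12: the free hydroxyl of 8 would be silylated (TESCl, imidazole) to give the 9-O-TES ester F1, so that the rearrangement runs through a neutral, non-chelated silyl ketene acetal (KHMDS, TMSCl, THF, −78 °C → rt, acidic work-up) instead of the dianion and gives the 9-O-TES acid F2, diastereomers being separated at this stage. LiAlH4 reduction would give the primary alcohol F3, and Dess–Martin oxidation of F3 gives aldehyde 12, so steps 6–8 are replaced.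

Step 16 (SmI2 ketyl–olefin cyclisation with sulfinate loss). What may go wrong: premature reductive cleavage of the allylic sulfone with intermolecular pinacol coupling, over-reduction of the newly formed acrylate, or poor facial selectivity at the ketyl carbon C8.

Step 17 (angeloylation of the hindered C8 hydroxyl). What may go wrong: slow acyl transfer to the flanked secondary alcohol, with competing Z→E isomerisation of the activated angeloyl unit to the tiglate. Fallback, setting out from 24 and coming back at 27, building the Z-alkene on the ester instead of transferring it: 24 would be acylated with the small acid 2-[bis(2,2,2-trifluoroethoxy)phosphoryl]propanoic acid (DCC, DMAP, CH2Cl2) to give the phosphonate ester F4, and Still–Gennari olefination of F4 with acetaldehyde (KHMDS, 18-crown-6, THF, −78 °C) should give the (Z)-2-methylbut-2-enoate 27.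

Further compounds
F1 | step 5 | (2E)-3-[(4R)-2,2-dimethyl-1,3-dioxolan-4-yl]-2-methylprop-2-en-1-yl (2R,3R)-4-[(4-methoxybenzyl)oxy]-2-methyl-3-[(triethylsilyl)oxy]butanoate | COc1ccc(COC[C@H](O[Si](CC)(CC)CC)[C@@H](C)C(=O)OC/C(C)=C/[C@@H]2COC(C)(C)O2)cc1
F2 | step 5 | (2S,3R)-2-{(1S)-1-[(4R)-2,2-dimethyl-1,3-dioxolan-4-yl]-2-methylprop-2-en-1-yl}-4-[(4-methoxybenzyl)oxy]-2-methyl-3-[(triethylsilyl)oxy]butanoic acid | COc1ccc(COC[C@H](O[Si](CC)(CC)CC)[C@@](C)(C(=O)O)[C@H](C(C)=C)[C@@H]2COC(C)(C)O2)cc1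
F3 | step 5 | (2R,3R)-2-{(1S)-1-[(4R)-2,2-dimethyl-1,3-dioxolan-4-yl]-2-methylprop-2-en-1-yl}-4-[(4-methoxybenzyl)oxy]-2-methyl-3-[(triethylsilyl)oxy]butan-1-ol | COc1ccc(COC[C@H](O[Si](CC)(CC)CC)[C@@](C)(CO)[C@H](C(C)=C)[C@@H]2COC(C)(C)O2)cc1
F4 | step 17 | ethyl 2-[(1R,2R,3R,4R,5S,6R)-2-({2-[bis(2,2,2-trifluoroethoxy)phosphoryl]propanoyl}oxy)-4-ethynyl-4-methyl-5-(prop-1-en-2-yl)-3,6-bis[(triethylsilyl)oxy]cyclohexyl]prop-2-enoate | C=C(C(=O)OCC)[C@@H]1[C@@H](OC(=O)C(C)P(=O)(OCC(F)(F)F)OCC(F)(F)F)[C@H](O[Si](CC)(CC)CC)[C@@](C)(C#C)[C@H](C(C)=C)[C@H]1O[Si](CC)(CC)CC
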